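The numbers in the tables are simulated with made-up constants; noise was put on by code.

Sunday's flask was the one I had to decide on: work it up at its last reading, or leave it stirring to the asked time.

- Sunday's: starting material 0.10 M; reagent 0.40 M; free catalyst 2.5 mM; the very flask that is asked about, followed so far
- flask: starting material 0.10 M; reagent 0.400 M; free catalyst 2.5 mM; time 1.5 h

Sunday's run (percent of the starting material charged)

| time / min | target / % | crystals / % | starting material / % |
|---|---|---|---|
| 1.33 | 24.1 | 0.9 | 54.3 |
| 3.00 | 22.7 | 1.8 | 38.9 |
| 8.00 | 15.0 | 4.7 | 19.8 |
| 20.0 | 9.0 | 6.0 | 6.0 |

(readings scatter by 0.3 percentage points)

- for target the crystals are counted in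
- as a solid, counted per litre of solution: crystals
- what was read earlier has a scatter of 0.3 percentage points, one standard deviation
- what may be going on: crystals <-> target; starting material + reagent <-> isomer of the product; target + free catalyst <-> isomer of the product + free catalyst; free catalyst -> spent catalyst; reagent + free catalyst + target -> free catalyst + over-reaction product; starting material + reagent <-> target

* amount of target and crystals together at 1.5 h, in percent of the starting material charged
* concentration of target in solution at 1.5 h, in percent of saturation

The target column counts the crystals in, so I took them off and divided what remained by starting material. That c(target)/c(starting material) in solution, which I called the pool ratio, read 0.520 at 8.00 min and 0.500 at 20.0 min, while starting material fell from 19.8% to 6.0%. Where the forward and back rates of one step balance, time drops out of such a ratio; I took this for a quasi-equilibrium, and the ratio is a reading with the scatter of its figures.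

So I reckoned the total at a later time as crystals plus the ratio times starting material. At 20.0 min the crystals stood at 6.0% and the dissolved part at 3 percentage points, with starting material lower than at the reading before, so I expected no gain in the total from waiting and set no figure of my own.

The forecast gave 4% and 70% of saturation, starting from the same observation: “Starting material stays about twice dissolved target”.

    crystals ⇌ target, rate k1*(cs1 - [target]) while solid is left; crystals form when [target] > cs1 (solubility = 1.40 mM, k = 0.0390 min⁻¹)
    starting material + reagent ⇌ isomer of the product (K = 130 M⁻¹, k = 0.610 M⁻¹ min⁻¹)
    target + free catalyst ⇌ isomer of the product + free catalyst, rate k3*[free catalyst]*[target] forward; the back reaction follows from the equilibrium constant (k = 1.50 M⁻¹ min⁻¹)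
    free catalyst → spent catalyst (k = 0.00710 min⁻¹)
    reagent + free catalyst + target → free catalyst + over-reaction product (k = 3.30 M⁻² min⁻¹)
    starting material + reagent ⇌ target (K = 1.40 M⁻¹, k = 1.20 M⁻¹ min⁻¹)

This flask gave 6.89% at 1.5 h, at 72.6% of saturation, with crystals at 5.87%, and the total was lower than at Sunday's last reading. A doubled coefficient of crystallising out gives 11.3%, further from the forecast; a run showing that would have counted against it. The pool ratio on the 2.37% of starting material left gives 1.19% dissolved, and this flask holds 1 point of dissolved target.

With 0.025 M of starting material, the 1.96% left gives 0.980% dissolved by the same ratio. That flask gave 1.03%, with crystals at 0%.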